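## Retrosynthetic overview

1. The target comes from its bis-TBS ether; the ten-membered carbocycle is closed last by ring-closing metathesis at C1=C10 (ring-cis olefin).
2. The C8 angelate is installed by Mitsunobu inversion of the C8 carbinol that the fragment coupling delivers.
3. Key disconnection C7–C8: intermolecular zinc Barbier allylation of a β,γ-unsaturated aldehyde (fragment B: C8–C10, C14) with an enantiopure 3-(bromomethyl)butenolide (fragment A: C1–C7, C11–C13, C15). This creates the α-methylene-γ-butyrolactone together with C7 and C8.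
4. Fragment A comes from Pd-catalysed carbonylative lactonisation of a (Z)-γ-hydroxy vinyl iodide, from CBS reduction of an ynenone (sets C6), from an enal made from but-2-yne-1,4-diol. Fragment B comes from 2-methylidenepropane-1,3-diol.
5. Ring order: the five-membered lactone first (as butenolide, converted into the α-methylene lactone in the coupling), then the ten-membered carbocycle.

Assumption: atom labels C1–C15 follow germacranolide numbering (C6 lactone O-carbon, C7 ring-fusion carbon, C8 angelate carbon, C14/C15 the CH2OH carbons on C10/C4), and CH2=CHCH2CH2ZnBr is bought as its THF solution.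

## Route

Step 1
Reactants: 1 but-2-yne-1,4-diol
Product: 2 4-[(tert-butyldimethylsilyl)oxy]but-2-yn-1-ol
Conditions: NaH (1.0 equiv), THF, 0 °C to rt; then TBSCl (1.0 equiv)
Reagents that add atoms: tert-butyldimethylsilyl chloride, CC(C)(C)[Si](C)(C)Cl
Why: Monosilylation of the sparingly soluble monosodium alkoxide of a symmetric diol (Williamson-type O-silylation) gives the mono-TBS ether; no stereocentre is involved.

Step 2
Reactants: 2 4-[(tert-butyldimethylsilyl)oxy]but-2-yn-1-ol
Product: 4 (Z)-4-[(tert-butyldimethylsilyl)oxy]-3-iodobut-2-en-1-ol, via cyclic vinylalanate 3 (not isolated)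
Conditions: NaAlH2(OCH2CH2OCH3)2, THF, 0 °C; then I2, THF, −78 °C
Reagents that add atoms: iodine, II
Why: Hydroxyl-directed trans-hydroalumination of the propargylic alcohol followed by iodinolysis with retention places iodine on C4 cis to the CH2OH carbon (C6), which fixes the later C4=C5 geometry.

Step 3
Reactants: 4 (Z)-4-[(tert-butyldimethylsilyl)oxy]-3-iodobut-2-en-1-ol; 5 but-3-en-1-ylzinc bromide (CH2=CHCH2CH2ZnBr)
Product: 6 (E)-3-{[(tert-butyldimethylsilyl)oxy]methyl}hepta-2,6-dien-1-ol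
Conditions: 5 (2.5 equiv), PdCl2(dppf) (5 mol%), THF, 45 °C
Reagents that add atoms: none
Why: Negishi sp2–sp3 cross-coupling proceeds with retention of alkene geometry, so the butenyl chain (C3–C1) ends up cis to C6 as the target requires.

Step 4
Reactants: 6 (E)-3-{[(tert-butyldimethylsilyl)oxy]methyl}hepta-2,6-dien-1-ol
Product: 7 (E)-3-{[(tert-butyldimethylsilyl)oxy]methyl}hepta-2,6-dienal
Conditions: MnO2 (excess), CH2Cl2, rt
Reagents that add atoms: none
Why: Chemoselective MnO2 oxidation of the allylic alcohol gives the β,β-disubstituted enal without E/Z isomerisation or attack on the silyl ether.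

Step 5
Reactants: 8 prop-2-yn-1-ol
Product: 9 1-methoxy-4-[(prop-2-yn-1-yloxy)methyl]benzene
Conditions: NaH, 4-methoxybenzyl chloride, Bu4NI (cat.), THF/DMF, 0 °C to rt
Reagents that add atoms: 4-methoxybenzyl chloride, COc1ccc(CCl)cc1
Why: Williamson ether synthesis protects the future C13 oxygen as a PMB ether that is orthogonal to the TBS ethers.

Step 6
Reactants: 9 1-methoxy-4-[(prop-2-yn-1-yloxy)methyl]benzene; 7 (E)-3-{[(tert-butyldimethylsilyl)oxy]methyl}hepta-2,6-dienal
Product: 11 rac-(E)-6-{[(tert-butyldimethylsilyl)oxy]methyl}-1-[(4-methoxybenzyl)oxy]deca-5,9-dien-2-yn-4-ol, via lithium acetylide 10 (not isolated)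
Conditions: 9, n-BuLi, THF, −78 °C; then 7, −78 to −20 °C
Reagents that add atoms: none
Why: 1,2-Addition of the lithium acetylide to the enal forms the C6–C7 bond; the carbinol is racemic at this stage and is corrected in the next two steps.

Step 7
Reactants: 11 rac-(E)-6-{[(tert-butyldimethylsilyl)oxy]methyl}-1-[(4-methoxybenzyl)oxy]deca-5,9-dien-2-yn-4-ol
Product: 12 (E)-6-{[(tert-butyldimethylsilyl)oxy]methyl}-1-[(4-methoxybenzyl)oxy]deca-5,9-dien-2-yn-4-one
Conditions: MnO2 (excess), CH2Cl2, rt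
Reagents that add atoms: none
Why: The doubly activated (allylic and propargylic) alcohol is oxidised rapidly by MnO2 to the cross-conjugated ynenone under neutral conditions.

Step 8
Reactants: 12 (E)-6-{[(tert-butyldimethylsilyl)oxy]methyl}-1-[(4-methoxybenzyl)oxy]deca-5,9-dien-2-yn-4-one
Product: 13 (4R,5E)-6-{[(tert-butyldimethylsilyl)oxy]methyl}-1-[(4-methoxybenzyl)oxy]deca-5,9-dien-2-yn-4-ol
Conditions: (R)-1-methyl-3,3-diphenyltetrahydro-1H,3H-pyrrolo[1,2-c][1,3,2]oxazaborole ((R)-Me-CBS, 0.5 equiv), catecholborane, toluene, −78 °C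
Reagents that add atoms: none
Why: In this Corey–Bakshi–Shibata reduction the trisubstituted alkenyl group acts as the large substituent and the linear alkynyl group as the small one, so the (R)-catalyst gives the (R)-carbinol (C6); catecholborane at −78 °C does not hydroborate the alkenes.

Step 9
Reactants: 13 (4R,5E)-6-{[(tert-butyldimethylsilyl)oxy]methyl}-1-[(4-methoxybenzyl)oxy]deca-5,9-dien-2-yn-4-ol
Product: 15 (2Z,4R,5E)-6-{[(tert-butyldimethylsilyl)oxy]methyl}-2-iodo-1-[(4-methoxybenzyl)oxy]deca-2,5,9-trien-4-ol, via cyclic vinylalanate 14 (not isolated)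
Conditions: NaAlH2(OCH2CH2OCH3)2, THF, −20 to 0 °C; then I2, THF, −78 °C
Reagents that add atoms: iodine, II
Why: The C6 alkoxide directs trans-hydroalumination of the alkyne and iodinolysis gives the (Z)-γ-hydroxy vinyl iodide with iodine on C11 cis to C6; the C6 stereocentre is not touched.

Step 10
Reactants: 15 (2Z,4R,5E)-6-{[(tert-butyldimethylsilyl)oxy]methyl}-2-iodo-1-[(4-methoxybenzyl)oxy]deca-2,5,9-trien-4-ol
Product: 16 (5R)-5-[(1E)-2-{[(tert-butyldimethylsilyl)oxy]methyl}hexa-1,5-dien-1-yl]-3-{[(4-methoxybenzyl)oxy]methyl}furan-2(5H)-one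
Conditions: PdCl2(PPh3)2 (5 mol%), CO (1 atm), K2CO3, THF, 40 °C
Reagents that add atoms: carbon monoxide, [C-]#[O+]
Why: Palladium-catalysed carbonylative lactonisation (oxidative addition into C–I, CO insertion, capture of the acyl-palladium by the cis C6 hydroxyl) closes the butenolide and supplies C12, with retention at C6 under a mild heterogeneous base.

Step 11
Reactants: 16 (5R)-5-[(1E)-2-{[(tert-butyldimethylsilyl)oxy]methyl}hexa-1,5-dien-1-yl]-3-{[(4-methoxybenzyl)oxy]methyl}furan-2(5H)-one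
Product: 17 (5R)-5-[(1E)-2-{[(tert-butyldimethylsilyl)oxy]methyl}hexa-1,5-dien-1-yl]-3-(hydroxymethyl)furan-2(5H)-one
Conditions: DDQ, CH2Cl2/pH 7 buffer, 0 °C to rt
Reagents that add atoms: none
Why: Oxidative cleavage of the PMB ether with DDQ is neutral, leaves the TBS ether and the isolated alkenes alone, and does not epimerise the γ-position of the butenolide.

Step 12
Reactants: 17 (5R)-5-[(1E)-2-{[(tert-butyldimethylsilyl)oxy]methyl}hexa-1,5-dien-1-yl]-3-(hydroxymethyl)furan-2(5H)-one
Product: 18 (5R)-3-(bromomethyl)-5-[(1E)-2-{[(tert-butyldimethylsilyl)oxy]methyl}hexa-1,5-dien-1-yl]furan-2(5H)-one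
Conditions: CBr4, PPh3, CH2Cl2, 0 °C
Reagents that add atoms: carbon tetrabromide, BrC(Br)(Br)Br
Why: Appel bromination converts the primary allylic alcohol into the allylic bromide under neutral conditions, so the base-sensitive C6 stereocentre is preserved (fragment A).

Step 13
Reactants: 19 2-methylidenepropane-1,3-diol
Product: 20 2-{[(tert-butyldimethylsilyl)oxy]methyl}prop-2-en-1-ol
Conditions: NaH (1.0 equiv), THF, 0 °C to rt; then TBSCl (1.0 equiv)
Reagents that add atoms: tert-butyldimethylsilyl chloride, CC(C)(C)[Si](C)(C)Cl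
Why: Monosilylation of the monosodium alkoxide of the symmetric diol protects the future C14 oxygen; no stereocentre is involved.

Step 14
Reactants: 20 2-{[(tert-butyldimethylsilyl)oxy]methyl}prop-2-en-1-ol
Product: 21 {[2-(bromomethyl)prop-2-en-1-yl]oxy}(tert-butyl)dimethylsilane
Conditions: CBr4, PPh3, CH2Cl2, 0 °C
Reagents that add atoms: carbon tetrabromide, BrC(Br)(Br)Br
Why: Appel bromination of the primary allylic alcohol gives the allylic bromide without disturbing the silyl ether.

Step 15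
Reactants: 21 {[2-(bromomethyl)prop-2-en-1-yl]oxy}(tert-butyl)dimethylsilane
Product: 23 3-{[(tert-butyldimethylsilyl)oxy]methyl}but-3-en-1-ol, via allylzinc bromide 22 (not isolated)
Conditions: Zn dust, 37% aq. CH2O, THF/sat. aq. NH4Cl, 0 °C to rt
Reagents that add atoms: formaldehyde, C=O
Why: Aqueous zinc Barbier allylation of formaldehyde adds one carbon (C8) to the symmetric 2-substituted allyl unit, so only one regioisomer can form.

Step 16
Reactants: 23 3-{[(tert-butyldimethylsilyl)oxy]methyl}but-3-en-1-ol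
Product: 24 3-{[(tert-butyldimethylsilyl)oxy]methyl}but-3-enal
Conditions: Dess–Martin periodinane, pyridine, CH2Cl2, 0 °C to rt; used at once without storage
Reagents that add atoms: none
Why: Buffered Dess–Martin oxidation gives the β,γ-unsaturated aldehyde (fragment B) under neutral conditions that avoid migration of the alkene into conjugation.

Step 17
Reactants: 18 (5R)-3-(bromomethyl)-5-[(1E)-2-{[(tert-butyldimethylsilyl)oxy]methyl}hexa-1,5-dien-1-yl]furan-2(5H)-one; 24 3-{[(tert-butyldimethylsilyl)oxy]methyl}but-3-enal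
Product: 26 (4R,5R)-4-[(1S)-1-hydroxy-3-{[(tert-butyldimethylsilyl)oxy]methyl}but-3-en-1-yl]-5-[(1E)-2-{[(tert-butyldimethylsilyl)oxy]methyl}hexa-1,5-dien-1-yl]-3-methylideneoxolan-2-one, via butenolide allylzinc bromide 25 (not isolated)
Conditions: Zn dust (3 equiv), 24 (1.5 equiv), THF/sat. aq. NH4Cl (3:1), 0 °C to rt
Reagents that add atoms: none
Why: In this zinc Barbier carbonyl allylation the allylzinc from 18 adds through its γ-carbon (C7) in a closed Zimmerman–Traxler chair on the face opposite the C6 dienyl chain (trans lactone, C7 R) with the aldehyde substituent equatorial (anti adduct, C8 S), forming the C7–C8 bond and the α-methylene-γ-butyrolactone in one operation.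

Step 18
Reactants: 26 (4R,5R)-4-[(1S)-1-hydroxy-3-{[(tert-butyldimethylsilyl)oxy]methyl}but-3-en-1-yl]-5-[(1E)-2-{[(tert-butyldimethylsilyl)oxy]methyl}hexa-1,5-dien-1-yl]-3-methylideneoxolan-2-one; 27 angelic acid ((Z)-2-methylbut-2-enoic acid)
Product: 28 (1R)-3-{[(tert-butyldimethylsilyl)oxy]methyl}-1-[(2R,3R)-2-[(1E)-2-{[(tert-butyldimethylsilyl)oxy]methyl}hexa-1,5-dien-1-yl]-4-methylidene-5-oxooxolan-3-yl]but-3-en-1-yl (Z)-2-methylbut-2-enoate
Conditions: 27 (3 equiv), PPh3, DIAD, toluene, 0 °C to rt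
Reagents that add atoms: none
Why: Mitsunobu esterification displaces the activated C8 oxyphosphonium by angelate in an SN2 step, which inverts C8 from S to the required R and installs the ester under neutral conditions that keep the Z-enoate and the α-methylene lactone intact.

Step 19
Reactants: 28 (1R)-3-{[(tert-butyldimethylsilyl)oxy]methyl}-1-[(2R,3R)-2-[(1E)-2-{[(tert-butyldimethylsilyl)oxy]methyl}hexa-1,5-dien-1-yl]-4-methylidene-5-oxooxolan-3-yl]but-3-en-1-yl (Z)-2-methylbut-2-enoate
Product: 29 (3aR,4R,6E,10E,11aR)-6,10-bis({[(tert-butyldimethylsilyl)oxy]methyl})-3-methylidene-2-oxo-2,3,3a,4,5,8,9,11a-octahydrocyclodeca[b]furan-4-yl (Z)-2-methylbut-2-enoate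
Conditions: second-generation Hoveyda–Grubbs catalyst RuCl2(=CH-C6H4-2-OiPr)(H2IMes) (15 mol%), 1,4-benzoquinone (cat.), toluene (0.5 mM), 80 °C
Reagents that add atoms: none
Why: Ring-closing metathesis between the terminal vinyl group and the 1,1-disubstituted alkene closes the ten-membered carbocycle at C1=C10; the medium ring is expected to favour the ring-cis trisubstituted olefin (descriptor E because CH2O outranks the ring CH2), and the electron-poor angelate and α-methylene alkenes do not compete.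

Step 20
Reactants: 29 (3aR,4R,6E,10E,11aR)-6,10-bis({[(tert-butyldimethylsilyl)oxy]methyl})-3-methylidene-2-oxo-2,3,3a,4,5,8,9,11a-octahydrocyclodeca[b]furan-4-yl (Z)-2-methylbut-2-enoate
Product: 30 (3aR,4R,6E,10E,11aR)-6,10-bis(hydroxymethyl)-3-methylidene-2-oxo-2,3,3a,4,5,8,9,11a-octahydrocyclodeca[b]furan-4-yl (Z)-2-methylbut-2-enoate
Conditions: HF·pyridine, pyridine, THF, 0 °C to rt
Reagents that add atoms: none
Why: Buffered fluoride desilylation removes both primary allylic TBS ethers without touching the angelate, the α-methylene lactone or any stereocentre, giving the target.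

## Compound list

1 | but-2-yne-1,4-diol | OCC#CCO | starting material
2 | 4-[(tert-butyldimethylsilyl)oxy]but-2-yn-1-ol | OCC#CCO[Si](C)(C)C(C)(C)C | intermediate
3 | cyclic vinylalanate from 2 (sodium 3-{[(tert-butyldimethylsilyl)oxy]methyl}-2,2-bis(2-methoxyethoxy)-2,5-dihydro-1,2-oxaluminol-2-uide) | [Na+].COCCO[Al-]1(OCCOC)OCC=C1CO[Si](C)(C)C(C)(C)C | intermediate
4 | (Z)-4-[(tert-butyldimethylsilyl)oxy]-3-iodobut-2-en-1-ol | OC/C=C(\I)CO[Si](C)(C)C(C)(C)C | intermediate
5 | but-3-en-1-ylzinc bromide | C=CCC[Zn]Br | starting material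
6 | (E)-3-{[(tert-butyldimethylsilyl)oxy]methyl}hepta-2,6-dien-1-ol | OC/C=C(\CCC=C)CO[Si](C)(C)C(C)(C)C | intermediate
7 | (E)-3-{[(tert-butyldimethylsilyl)oxy]methyl}hepta-2,6-dienal | O=C/C=C(\CCC=C)CO[Si](C)(C)C(C)(C)C | intermediate
8 | prop-2-yn-1-ol | C#CCO | starting material
9 | 1-methoxy-4-[(prop-2-yn-1-yloxy)methyl]benzene | C#CCOCc1ccc(OC)cc1 | intermediate
10 | lithium acetylide of 9 ({3-[(4-methoxybenzyl)oxy]prop-1-yn-1-yl}lithium) | [Li]C#CCOCc1ccc(OC)cc1 | intermediate
11 | rac-(E)-6-{[(tert-butyldimethylsilyl)oxy]methyl}-1-[(4-methoxybenzyl)oxy]deca-5,9-dien-2-yn-4-ol | COc1ccc(COCC#CC(O)/C=C(\CCC=C)CO[Si](C)(C)C(C)(C)C)cc1 | intermediate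
12 | (E)-6-{[(tert-butyldimethylsilyl)oxy]methyl}-1-[(4-methoxybenzyl)oxy]deca-5,9-dien-2-yn-4-one | COc1ccc(COCC#CC(=O)/C=C(\CCC=C)CO[Si](C)(C)C(C)(C)C)cc1 | intermediate
13 | (4R,5E)-6-{[(tert-butyldimethylsilyl)oxy]methyl}-1-[(4-methoxybenzyl)oxy]deca-5,9-dien-2-yn-4-ol | COc1ccc(COCC#C[C@H](O)/C=C(\CCC=C)CO[Si](C)(C)C(C)(C)C)cc1 | intermediate
14 | cyclic vinylalanate from 13 (sodium (5R)-2,2-bis(2-methoxyethoxy)-3-{[(4-methoxybenzyl)oxy]methyl}-5-[(1E)-2-{[(tert-butyldimethylsilyl)oxy]methyl}hexa-1,5-dien-1-yl]-2,5-dihydro-1,2-oxaluminol-2-uide) | [Na+].COCCO[Al-]1(OCCOC)O[C@H](/C=C(\CCC=C)CO[Si](C)(C)C(C)(C)C)C=C1COCc1ccc(OC)cc1 | intermediate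
15 | (2Z,4R,5E)-6-{[(tert-butyldimethylsilyl)oxy]methyl}-2-iodo-1-[(4-methoxybenzyl)oxy]deca-2,5,9-trien-4-ol | COc1ccc(COC/C(I)=C/[C@H](O)/C=C(\CCC=C)CO[Si](C)(C)C(C)(C)C)cc1 | intermediate
16 | (5R)-5-[(1E)-2-{[(tert-butyldimethylsilyl)oxy]methyl}hexa-1,5-dien-1-yl]-3-{[(4-methoxybenzyl)oxy]methyl}furan-2(5H)-one | COc1ccc(COCC2=C[C@@H](/C=C(\CCC=C)CO[Si](C)(C)C(C)(C)C)OC2=O)cc1 | intermediate
17 | (5R)-5-[(1E)-2-{[(tert-butyldimethylsilyl)oxy]methyl}hexa-1,5-dien-1-yl]-3-(hydroxymethyl)furan-2(5H)-one | OCC1=C[C@@H](/C=C(\CCC=C)CO[Si](C)(C)C(C)(C)C)OC1=O | intermediate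
18 | (5R)-3-(bromomethyl)-5-[(1E)-2-{[(tert-butyldimethylsilyl)oxy]methyl}hexa-1,5-dien-1-yl]furan-2(5H)-one | BrCC1=C[C@@H](/C=C(\CCC=C)CO[Si](C)(C)C(C)(C)C)OC1=O | intermediate
19 | 2-methylidenepropane-1,3-diol | C=C(CO)CO | starting material
20 | 2-{[(tert-butyldimethylsilyl)oxy]methyl}prop-2-en-1-ol | C=C(CO)CO[Si](C)(C)C(C)(C)C | intermediate
21 | {[2-(bromomethyl)prop-2-en-1-yl]oxy}(tert-butyl)dimethylsilane | C=C(CBr)CO[Si](C)(C)C(C)(C)C | intermediate
22 | allylzinc bromide from 21 (bromo(2-{[(tert-butyldimethylsilyl)oxy]methyl}prop-2-en-1-yl)zinc) | C=C(C[Zn]Br)CO[Si](C)(C)C(C)(C)C | intermediate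
23 | 3-{[(tert-butyldimethylsilyl)oxy]methyl}but-3-en-1-ol | C=C(CCO)CO[Si](C)(C)C(C)(C)C | intermediate
24 | 3-{[(tert-butyldimethylsilyl)oxy]methyl}but-3-enal | C=C(CC=O)CO[Si](C)(C)C(C)(C)C | intermediate
25 | butenolide allylzinc bromide from 18 (bromo{[(5R)-5-[(1E)-2-{[(tert-butyldimethylsilyl)oxy]methyl}hexa-1,5-dien-1-yl]-2-oxo-2,5-dihydrofuran-3-yl]methyl}zinc) | Br[Zn]CC1=C[C@@H](/C=C(\CCC=C)CO[Si](C)(C)C(C)(C)C)OC1=O | intermediate
26 | (4R,5R)-4-[(1S)-1-hydroxy-3-{[(tert-butyldimethylsilyl)oxy]methyl}but-3-en-1-yl]-5-[(1E)-2-{[(tert-butyldimethylsilyl)oxy]methyl}hexa-1,5-dien-1-yl]-3-methylideneoxolan-2-one | C=C1C(=O)O[C@H](/C=C(\CCC=C)CO[Si](C)(C)C(C)(C)C)[C@H]1[C@@H](O)CC(=C)CO[Si](C)(C)C(C)(C)C | intermediate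
27 | angelic acid, (Z)-2-methylbut-2-enoic acid | C/C=C(/C)C(=O)O | starting material
28 | (1R)-3-{[(tert-butyldimethylsilyl)oxy]methyl}-1-[(2R,3R)-2-[(1E)-2-{[(tert-butyldimethylsilyl)oxy]methyl}hexa-1,5-dien-1-yl]-4-methylidene-5-oxooxolan-3-yl]but-3-en-1-yl (Z)-2-methylbut-2-enoate | C=C1C(=O)O[C@H](/C=C(\CCC=C)CO[Si](C)(C)C(C)(C)C)[C@H]1[C@H](OC(=O)/C(C)=C\C)CC(=C)CO[Si](C)(C)C(C)(C)C | intermediate
29 | (3aR,4R,6E,10E,11aR)-6,10-bis({[(tert-butyldimethylsilyl)oxy]methyl})-3-methylidene-2-oxo-2,3,3a,4,5,8,9,11a-octahydrocyclodeca[b]furan-4-yl (Z)-2-methylbut-2-enoate | C=C1C(=O)O[C@@H]2/C=C(/CO[Si](C)(C)C(C)(C)C)CC/C=C(/CO[Si](C)(C)C(C)(C)C)C[C@@H](OC(=O)/C(C)=C\C)[C@@H]12 | intermediate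
30 | (3aR,4R,6E,10E,11aR)-6,10-bis(hydroxymethyl)-3-methylidene-2-oxo-2,3,3a,4,5,8,9,11a-octahydrocyclodeca[b]furan-4-yl (Z)-2-methylbut-2-enoate | C=C1C(=O)O[C@@H]2/C=C(/CO)CC/C=C(/CO)C[C@@H](OC(=O)/C(C)=C\C)[C@@H]12 | target

## Step count and risks

Total step count: 20. Longest linear sequence: 15 steps (steps 1–4, 6–12, 17–20, from but-2-yne-1,4-diol).

The three steps most likely to fail:

Step 17 (Barbier coupling). Aldehyde 24 can isomerise into conjugation in the aqueous medium, the bromide 18 can be reduced or dimerised by zinc, and the C8 selectivity rests on the chair model (anti adduct, C8 S); the C8 configuration of 26 must be confirmed before step 18. The fallback sets out from 18 and replaces the in situ allylzinc by an isolated allylboron reagent. Borylation of 18 with bis(pinacolato)diboron and Pd2(dba)3 (cat.) in THF at 60 °C gives the butenolide pinacol allylboronate F1. Allylboration of aldehyde 24 with this boronate, catalysed by Sc(OTf)3 in toluene from −78 °C to rt, runs through the same closed chair under anhydrous conditions. Hydrolysis of the borate on work-up comes back to the route at 26.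

Step 18 (Mitsunobu inversion with angelic acid). The hindered secondary carbinol may eliminate towards the allylic C9 or C7 positions, and the angelate may partly isomerise to tiglate. The fallback sets out from 26 and separates activation from displacement. Chloromethanesulfonyl chloride and pyridine in CH2Cl2 at 0 °C give the C8 chloromethanesulfonate F2. SN2 displacement with caesium angelate (27, Cs2CO3, 18-crown-6, toluene, 60 °C) inverts C8 and comes back to the route at 28.

Step 19 (ring-closing metathesis). Closing a ten-membered ring with a trisubstituted olefin can stall or give oligomers. The fallback sets out from 26 and changes the order of events, cyclising the less encumbered free carbinol before esterification. Ring-closing metathesis of 26 under the same high dilution gives the macrocyclic C8 S alcohol F3. Mitsunobu esterification of this alcohol with 27 (PPh3, DIAD, toluene) inverts C8 on the ring and comes back to the route at 29.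

Further compounds

F1 | step 17 | (5R)-5-[(1E)-2-{[(tert-butyldimethylsilyl)oxy]methyl}hexa-1,5-dien-1-yl]-3-[(4,4,5,5-tetramethyl-1,3,2-dioxaborolan-2-yl)methyl]furan-2(5H)-one | CC1(C)OB(CC2=C[C@@H](/C=C(\CCC=C)CO[Si](C)(C)C(C)(C)C)OC2=O)OC1(C)C
F2 | step 18 | (1S)-3-{[(tert-butyldimethylsilyl)oxy]methyl}-1-[(2R,3S)-2-[(1E)-2-{[(tert-butyldimethylsilyl)oxy]methyl}hexa-1,5-dien-1-yl]-4-methylidene-5-oxooxolan-3-yl]but-3-en-1-yl chloromethanesulfonate | C=C1C(=O)O[C@H](/C=C(\CCC=C)CO[Si](C)(C)C(C)(C)C)[C@H]1[C@@H](OS(=O)(=O)CCl)CC(=C)CO[Si](C)(C)C(C)(C)C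
F3 | step 19 | (3aR,4S,6E,10E,11aR)-6,10-bis({[(tert-butyldimethylsilyl)oxy]methyl})-4-hydroxy-3-methylidene-3a,4,5,8,9,11a-hexahydrocyclodeca[b]furan-2(3H)-one | C=C1C(=O)O[C@@H]2/C=C(/CO[Si](C)(C)C(C)(C)C)CC/C=C(/CO[Si](C)(C)C(C)(C)C)C[C@H](O)[C@@H]12
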